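Read the split first.

all flasks: X 20 mM
- ochre: G 20 mM; the very flask that is asked about, followed so far
- grey: G 30 mM; run made earlier
- flask: G 20.0 mM; time 50 h

| run | time / h | Z / % | L / % |
|---|---|---|---|
| ochre | 0.500 | 20.8 | 18.2 |
| ochre | 0.667 | 21.9 | 20.2 |
| ochre | 1.00 | 22.8 | 22.8 |
| ochre | 1.50 | 23.4 | 24.6 |
| ochre | 2.50 | 22.8 | 26.2 |
| ochre | 4.00 | 22.6 | 26.5 |
| ochre | 6.00 | 23.2 | 26.5 |
| grey | 3.00 | 31.8 | 22.1 |
| grey | 6.00 | 31.3 | 21.6 |
| grey | 8.00 | 31.6 | 21.4 |
| grey | 12.0 | 31.7 | 22.0 |
| grey | 15.0 | 31.2 | 21.2 |
| grey | 20.0 | 31.5 | 21.5 |

(standard deviation of a reading: 0.3 percentage points)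

* why nothing more happens at 50 h, or that something still does (forward and back rates have come level / all of X has reacted / G has run out first / it is still moving)
* the Z standing at 50 h, as a percentage of the X charged
* the L standing at 50 h, as a percentage of the X charged

- the reaction counts as stopped when no species that holds the X changes by six tenths of a point or more over the second half of the time

Why not call the plateau a balance? From 2.50 h on, ochre stands at Z 22.9 % and L 26.4 %, so the split, Z standing over L standing, is 0.866. Grey, averaged over its run, stands at Z 31.5 % and L 21.6 %, a split of 1.46, larger than ochre's. Two products holding the same X and G, in balance with each other at one temperature, keep one ratio whatever G is charged, so I read kinetic control: Z and L compete for X.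

By what rule? Take average G as the midpoint between the charge and what Z and L leave: 15.1 mM in ochre, 24.7 mM in grey. The split rose by a factor of 1.69, average G by 1.64. So the readings give 0.0582 mM⁻¹ as the split constant, the split divided by average G, taken over both runs.

And the 50.7 % of ochre's X that is neither Z nor L? I put free X at the stop at 0 % and the gap in products not read, but no reading shows this directly.

Your answer for this flask? It has ochre's charge and grey shows no drift up to 20.0 h, so Z 22.9 % and L 26.4 %, stopped with X reacted away.

The forecast says forward and back rates have come level, with Z 22.9 % (22.2 % to 23.6 %) and L 26.5 % (25.8 % to 27.3 %): "Reaction has therefore stopped with both ends still available, which means forward and back rates have balanced." I differ from it on the stop.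

The flask gives: all of X has reacted, Z 22.9 %, L 26.4 %.

    2 X → J (k = 0.0260 M⁻¹ s⁻¹)
    Z ⇌ Q (K = 0.280, k = 8.90 × 10⁻⁵ s⁻¹)
    X + G → L, rate k3*[X] as long as [G] is above zero (k = 2.40 × 10⁻⁴ s⁻¹)
    X + G → Z (k = 0.0190 M⁻¹ s⁻¹)

At 50 h this flask holds X 0 % and G 44.3 % of its charge, while the gap stands as J 44.3 % and Q 6.41 %, counted in the X they hold. Its split is 0.867, and the split constant times its average G, reckoned from Z and L, gives 0.878, which is no test, as ochre went into the constant. For the neighbour charged with 50 mM of G, the midpoint reckoned with grey's Z and L puts average G at 44.7 mM and the split at 2.60. That neighbour stands at Z 42.4 % and L 16.0 %, a split of 2.65.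

The earlier runs and the new flask were generated by integration for an exercise; noise was put on by code.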